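**Retrosynthetic overview**
- The (3R)-isoflavan comes from reductive cleavage of the benzylic C11a–O bond of the (6aR,11aR)-pterocarpan; C6a of the pterocarpan becomes C3 of the target.
- The pterocarpan comes from a racemic, acyclic 1,2-diarylallyl alcohol in one flask: Ru dehydrogenation, oxa-Michael closure, reduction with dynamic kinetic resolution, acid closure.
- The allyl alcohol comes from forming the C3–C4 bond between an α-styryllithium (Shapiro reaction on the ring B acetophenone) and the ring A salicylaldehyde.
- The ring B ketone comes from 2,4-dihydroxyacetophenone, prenyl bromide and MeI. The ring A aldehyde comes from 2,4-dihydroxy-6-methoxybenzaldehyde and TBSCl.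
- Ring order: both benzene rings are bought. Pyran ring C and the dihydrofuran ring form together in step 6, and the dihydrofuran ring is opened again in step 7.

Assumption: 2,4-dihydroxy-6-methoxybenzaldehyde is bought as a catalogue compound.

**Step 1**
Reactants: 1 2,4-dihydroxyacetophenone; 2 prenyl bromide (1-bromo-3-methylbut-2-ene)
Product: 3 1-[2,4-dihydroxy-3-(3-methylbut-2-enyl)phenyl]ethanone
Conditions: KOH (1.1 equiv), H2O/MeOH, 0 to 23 °C
Reagents that add atoms: none
Why: Phenolate C-alkylation places the prenyl group at C3, the carbon flanked by both oxygens; this is a known preparation with a moderate yield (about 35 %) from very cheap materials, and no stereocentre forms.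

**Step 2**
Reactants: 3 1-[2,4-dihydroxy-3-(3-methylbut-2-enyl)phenyl]ethanone
Product: 4 1-[2-hydroxy-4-methoxy-3-(3-methylbut-2-enyl)phenyl]ethanone
Conditions: MeI (1.05 equiv), K2CO3 (1.1 equiv), acetone, 40 °C
Reagents that add atoms: methyl iodide, CI
Why: In this Williamson ether synthesis the 2-OH is held in a hydrogen bond to the acetyl oxygen, so only the 4-OH is methylated.

**Step 3**
Reactants: 4 1-[2-hydroxy-4-methoxy-3-(3-methylbut-2-enyl)phenyl]ethanone
Product: 5 (E)-N'-{1-[2-hydroxy-4-methoxy-3-(3-methylbut-2-enyl)phenyl]ethylidene}-2,4,6-triisopropylbenzenesulfonohydrazide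
Conditions: 2,4,6-triisopropylbenzenesulfonyl hydrazide (1.05 equiv), conc. HCl (cat.), MeCN, 23 °C
Reagents that add atoms: 2,4,6-triisopropylbenzenesulfonyl hydrazide, CC(C)c1cc(C(C)C)c(S(=O)(=O)NN)c(C(C)C)c1
Why: Acid-catalysed hydrazone condensation gives the E isomer (N–H syn to the methyl group, phenol hydrogen-bonded to the imine nitrogen), which is the geometry the Shapiro deprotonation needs; catalytic acid at 23 °C does not touch the prenyl group.

**Step 4**
Reactants: 6 2,4-dihydroxy-6-methoxybenzaldehyde
Product: 7 4-(tert-butyldimethylsilyloxy)-2-hydroxy-6-methoxybenzaldehyde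
Conditions: TBSCl (1.05 equiv), imidazole (1.1 equiv), CH2Cl2, 0 °C
Reagents that add atoms: tert-butyldimethylsilyl chloride, CC(C)(C)[Si](C)(C)Cl
Why: Selective O-silylation takes the free, more acidic 4-OH, while the 2-OH stays chelated to the formyl group and is kept free for the later ring closure.

**Step 5**
Reactants: 5 (E)-trisylhydrazone of ketone 4; 7 4-(tert-butyldimethylsilyloxy)-2-hydroxy-6-methoxybenzaldehyde
Product: 10 rac-1-[4-(tert-butyldimethylsilyloxy)-2-hydroxy-6-methoxyphenyl]-2-[2-hydroxy-4-methoxy-3-(3-methylbut-2-enyl)phenyl]prop-2-en-1-ol, via dilithiated alpha-styryl anion 8 (not isolated), via sodium phenolate 9 (not isolated)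
Conditions: 5, n-BuLi (3.1 equiv), THF, −78 to 0 °C (N2 off), recool to −78 °C; separately 7, NaH (1.0 equiv), THF, 0 °C, then cannulate into 8; −78 to −20 °C; H2O quench, work-up at pH 7–8, used crude
Reagents that add atoms: none
Why: In the Shapiro reaction the trianion of 5 loses sulfinate and N2 to give vinyllithium 8, which adds 1,2 to the formyl group of the pre-formed phenolate 9 (NaH spares one equivalent of 8); the carbinol centre is left racemic because step 6 erases it.

**Step 6**
Reactants: 10 racemic 1,2-diarylallyl alcohol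
Product: 14 (6aR,11aR)-3-(tert-butyldimethylsilyloxy)-1,9-dimethoxy-10-(3-methylbut-2-enyl)pterocarpan, via aryl vinyl ketone 11 (not isolated), via racemising isoflavanone 12 (not isolated), via cis-(3R,4R)-isoflavan-4-ol 13 (not isolated)
Conditions: RuCl(p-cymene)[(R,R)-TsDPEN] (3 mol %), KOt-Bu (6 mol %), Et3N (0.5 equiv), toluene/t-AmOH 4:1, 45 °C, 16 h, argon; then AcOH (2 equiv), 23 °C, 1 h, same flask
Reagents that add atoms: none
Why: Proposed new method: the 16-electron Ru amide takes H2 from both enantiomers of the electron-rich allylic benzylic carbinol 10 to give vinyl ketone 11, whose ortho phenol closes the pyran ring by 6-endo oxa-Michael addition much faster than the millimolar Ru–H can reduce the C=C bond; Et3N racemises isoflavanone 12 through its enol while the stored Ru–H of the (R,R) catalyst reduces the (3R) ketone preferentially to the cis-(3R,4R) alcohol 13 (dynamic kinetic resolution sets C3 and C4); AcOH then ionises the trioxygenated benzylic alcohol and the 2'-phenol closes the cis-fused dihydrofuran ring without touching C6a; the closest known reaction types are Ru-catalysed asymmetric hydrogen-borrowing anti-Markovnikov hydroamination of racemic allylic alcohols, and asymmetric transfer hydrogenation of isoflavanones followed by acid cyclisation to pterocarpans.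

**Step 7**
Reactants: 14 (6aR,11aR)-3-(tert-butyldimethylsilyloxy)-1,9-dimethoxy-10-(3-methylbut-2-enyl)pterocarpan
Product: 17 (3R)-3-[2-hydroxy-4-methoxy-3-(3-methylbut-2-enyl)phenyl]-5-methoxychroman-7-ol (target), via sodium pterocarpan-3-olate 15 (not isolated), via para-quinone methide 16 (not isolated)
Conditions: NaOH (3 equiv, 2 M aq), NaBH4 (10 equiv), EtOH, 70 °C; then 1 M HCl to pH 6
Reagents that add atoms: none
Why: Hydroxide cleaves the aryl silyl ether, phenolate 15 expels the 2'-aryloxide from the para benzylic carbon (quinone methide elimination, as in alkaline cleavage of phenolic benzyl aryl ethers and in NaBH4/NaOH deoxygenation of p-hydroxybenzyl alcohols), and the large excess of NaBH4 adds hydride 1,6 to C4 of 16 before it can tautomerise; C3 takes no part, so the R configuration is kept, and the prenyl and methoxy groups are inert.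

**Compound list**
1 | 2,4-dihydroxyacetophenone | CC(=O)c1ccc(O)cc1O | starting material
2 | prenyl bromide | CC(C)=CCBr | starting material
3 | 1-[2,4-dihydroxy-3-(3-methylbut-2-enyl)phenyl]ethanone | CC(=O)c1ccc(O)c(CC=C(C)C)c1O | intermediate
4 | 1-[2-hydroxy-4-methoxy-3-(3-methylbut-2-enyl)phenyl]ethanone | CC(=O)c1ccc(OC)c(CC=C(C)C)c1O | intermediate
5 | (E)-2,4,6-triisopropylbenzenesulfonylhydrazone of 4 | C/C(=N\NS(=O)(=O)c1c(C(C)C)cc(C(C)C)cc1C(C)C)c1ccc(OC)c(CC=C(C)C)c1O | intermediate
6 | 2,4-dihydroxy-6-methoxybenzaldehyde | COc1cc(O)cc(O)c1C=O | starting material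
7 | 4-(tert-butyldimethylsilyloxy)-2-hydroxy-6-methoxybenzaldehyde | COc1cc(O[Si](C)(C)C(C)(C)C)cc(O)c1C=O | intermediate
8 | lithium 6-(1-lithioethenyl)-3-methoxy-2-(3-methylbut-2-enyl)phenolate | [Li]C(=C)c1ccc(OC)c(CC=C(C)C)c1O[Li] | intermediate
9 | sodium 5-(tert-butyldimethylsilyloxy)-2-formyl-3-methoxyphenolate | COc1cc(O[Si](C)(C)C(C)(C)C)cc([O-])c1C=O.[Na+] | intermediate
10 | rac-1-[4-(tert-butyldimethylsilyloxy)-2-hydroxy-6-methoxyphenyl]-2-[2-hydroxy-4-methoxy-3-(3-methylbut-2-enyl)phenyl]prop-2-en-1-ol | C=C(C(O)c1c(O)cc(O[Si](C)(C)C(C)(C)C)cc1OC)c1ccc(OC)c(CC=C(C)C)c1O | intermediate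
11 | 1-[4-(tert-butyldimethylsilyloxy)-2-hydroxy-6-methoxyphenyl]-2-[2-hydroxy-4-methoxy-3-(3-methylbut-2-enyl)phenyl]prop-2-en-1-one | C=C(C(=O)c1c(O)cc(O[Si](C)(C)C(C)(C)C)cc1OC)c1ccc(OC)c(CC=C(C)C)c1O | intermediate
12 | 7-(tert-butyldimethylsilyloxy)-3-[2-hydroxy-4-methoxy-3-(3-methylbut-2-enyl)phenyl]-5-methoxychroman-4-one (C3 racemising) | O=C1c2c(OC)cc(O[Si](C)(C)C(C)(C)C)cc2OCC1c1ccc(OC)c(CC=C(C)C)c1O | intermediate
13 | (3R,4R)-7-(tert-butyldimethylsilyloxy)-3-[2-hydroxy-4-methoxy-3-(3-methylbut-2-enyl)phenyl]-5-methoxychroman-4-ol (cis) | O[C@@H]1[C@H](c3ccc(OC)c(CC=C(C)C)c3O)COc2cc(O[Si](C)(C)C(C)(C)C)cc(OC)c12 | intermediate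
14 | (6aR,11aR)-3-(tert-butyldimethylsilyloxy)-1,9-dimethoxy-10-(3-methylbut-2-enyl)pterocarpan | O3[C@@H]1[C@H](c4ccc(OC)c(CC=C(C)C)c43)COc2cc(O[Si](C)(C)C(C)(C)C)cc(OC)c12 | intermediate
15 | sodium (6aR,11aR)-1,9-dimethoxy-10-(3-methylbut-2-enyl)pterocarpan-3-olate | O3[C@@H]1[C@H](c4ccc(OC)c(CC=C(C)C)c43)COc2cc([O-])cc(OC)c12.[Na+] | intermediate
16 | sodium 3-methoxy-6-[(3R)-5-methoxy-7-oxo-3,7-dihydro-2H-chromen-3-yl]-2-(3-methylbut-2-enyl)phenolate (para-quinone methide) | O=C1C=C(OC)C2=C[C@H](c3ccc(OC)c(CC=C(C)C)c3[O-])COC2=C1.[Na+] | intermediate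
17 | (3R)-3-[2-hydroxy-4-methoxy-3-(3-methylbut-2-enyl)phenyl]-5-methoxychroman-7-ol | COc1cc(O)cc2c1C[C@H](c1ccc(OC)c(CC=C(C)C)c1O)CO2 | target

**Step count and weak points**
Total steps: 7. Longest linear sequence: 6 (steps 1, 2, 3, 5, 6, 7).
The steps most likely to fail are step 6, then step 5, then step 7.

Step 6 can stall in three ways. The hindered carbinol may be dehydrogenated too slowly, hydrogen may escape as H2, or Ru–H may reduce the C=C bond of 11. The fallback separates the redox events. It sets out from 10, which MnO2 in CH2Cl2 oxidises to 11. On addition of Et3N, 11 closes to isoflavanone 12, which is now isolated. Ketone 12 is then reduced with an external reductant (RuCl(p-cymene)[(R,R)-TsDPEN], HCO2H/Et3N, EtOAc, 40 °C) to 13. AcOH treatment brings the sequence back to the route at 14. No compound outside the list is made (F0).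

Step 5 can fail because phenolate 9 is a hindered, strongly deactivated aldehyde for a hard and hindered carbanion. The fallback replaces the carbanion addition by a chromium-mediated Barbier-type coupling. It sets out from 5. The same anion 8 is quenched with I2 at −78 °C to give the vinyl iodide 6-(1-iodoethenyl)-3-methoxy-2-(3-methylbut-2-enyl)phenol F1. This is coupled with the neutral aldehyde 7 using CrCl2 (4 equiv) and NiCl2 (1 mol %) in DMF at 23 °C, where the oxophilic chromium activates the carbonyl group. The sequence comes back to the route at 10.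

Step 7 can fail if phenolate 15 opens too slowly. It can also fail if 16 tautomerises to the isoflav-3-ene, which costs yield and, should the isoflavene re-enter as 16, also ee. The fallback cleaves the benzylic C–O bond by electron transfer, so no quinone methide is involved. It sets out from 14. Li (4 equiv) in NH3/THF with t-BuOH (2 equiv) at −78 °C for 10 min gives the silyl ether 2-[(3R)-7-(tert-butyldimethylsilyloxy)-5-methoxychroman-3-yl]-5-methoxy-6-(3-methylbut-2-enyl)phenol F2. The isolated prenyl alkene is not reduced. Tetrabutylammonium fluoride in THF at 0 °C then gives 17, where the sequence rejoins the route.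

**Further compounds**
F0 | step 6 | none | none
F1 | step 5 | 6-(1-iodoethenyl)-3-methoxy-2-(3-methylbut-2-enyl)phenol | C=C(I)c1ccc(OC)c(CC=C(C)C)c1O
F2 | step 7 | 2-[(3R)-7-(tert-butyldimethylsilyloxy)-5-methoxychroman-3-yl]-5-methoxy-6-(3-methylbut-2-enyl)phenol | COc1cc(O[Si](C)(C)C(C)(C)C)cc2c1C[C@H](c1ccc(OC)c(CC=C(C)C)c1O)CO2
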